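The numbers in the tables stem from a simulated flask for substances that don't exist; scatter was added.

One feed time, 10 min, is my unit: autumn and midnight are both read at its end.

| flask | free monomer | pre-initiator | remark | time |
|---|---|---|---|---|
| elm | 0.25 M (fed, over 10 min) | 20 mM | run made earlier |  |
| cedar | 0.25 M (fed, over 10 min) | 46 mM | run made earlier |  |
| autumn | 0.25 M (fed, over 10 min) | 14 mM |  | 10 min |
| midnight | 0.25 M (fed, over 10 min) | 40 mM |  | 10 min |

| run | time / min | monomer in chains / % |
|---|---|---|
| elm | 1.33 | 2 |
| elm | 4.00 | 13 |
| elm | 6.00 | 32 |
| elm | 10.0 | 71 |
| cedar | 0.833 | 0 |
| cedar | 2.00 | 3 |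
| cedar | 4.00 | 22 |
| cedar | 10.0 | 89 |

(readings scatter by 1.5 percentage points)

- the average divides the monomer in chains by the number of chains begun, living and dead together
- the earlier runs do not show the number of chains; that part of a forecast is a guess
- percentages count the whole charge, also what has not yet gone in

- which of the two ends with the longer chains by the average number of monomer units in a chain (chains begun, living or dead) ("neither" if they lie within 10%) (autumn / midnight / neither)
- average number of monomer units in a chain (chains begun, living or dead) at the end, autumn
- average number of monomer units in a chain (chains begun, living or dead) at the end, midnight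

Your hunch is that length is the charge ratio, free monomer over pre-initiator: 17.9 for autumn, 6.25 for midnight. That ratio puts the whole charge in chains, so I need the part m still free at the end.

Let T be the feed time and κ the rate constant for free monomer entering chains. Once the chains run, the loss is pseudo-first-order in m, and the balance integrates in closed form:

dm/dt = 1/T − κm, so m(T) = (1 − e^(−D))/D, with D = κT.

This skips the slow start; elm holds 13% of its charge in chains at 4.00 min.

I read κ from the late readings. In elm, from 6.00 min to 10.0 min, chains gain 39 percentage points while free monomer stands at 28.0% and then 29.0%. So κ reads 0.342 min⁻¹. The same reading on cedar gives 0.770 min⁻¹. Per pre-initiator charged the two match, so I take κ = gc, with c the pre-initiator charged and g = 0.282 M⁻¹ s⁻¹.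

The feed number D, κ times the feed time, is my tool. I count one chain per pre-initiator charged, which is a guess, and length = (1 − m) × charge ratio.

Autumn: D = 2.37, m = 38.3%, length 11.0.

Midnight: D = 6.77, m = 14.8%, length 5.33.

So I say autumn is longer. The forecast also names autumn, with 11.5 and 5.7, higher than mine, and warns: “Chain counts are inferred, not observed”.

The flask gives autumn, with 11.7 against 6.06.

    free monomer + initiator → living end + monomer in chains (k = 0.100 M⁻¹ s⁻¹)
    free monomer + living end → monomer in chains + living end, rate k2*[living end]*[free monomer] (k = 0.340 M⁻¹ s⁻¹)
    pre-initiator → initiator (k = 0.0200 s⁻¹)

At 10.0 min, autumn holds 0.0138 M of living end from 14 mM of pre-initiator, and 35.8% of its charge is free monomer, where D = 2.37 gave 38.3%. A neighbour of autumn charged with 0.0056 M has the same feed time, so its feed number is 0.948 and the closed form leaves 64.6% free. That neighbour ends with 62.5% free monomer.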